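The route cuts the carbocycle (C1'–C6') at C1'–C6' and C3'–C4'. The key step exploits the fact that C1' is the only link between the two rings and that the functionalised carbons C4' (Cl, CH3) and C5' (Br) sit where an acetoacetate unit places an enone α-carbon and a ketone. One amine-catalysed Michael addition–aldol condensation–decarboxylation closes the ring, sets C1' and delivers that enone. Its precursor is an (E)-enal whose β-carbon (C1') hangs on the quaternary C6 of a 2,2,6-trimethyl-3,6-dihydropyran. This pyran (O1, C2–C6) comes from (S)-linalool, and the C5 hydroxyl is added at the end.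

Key step: step 4

Labels: pyran O1, C2 (gem-dimethyl), C3=C4, C5 (carbinol carbon of the target), C6 (C-methyl); carbocycle C1' (bonded to C6), C2', C3', C4' (Cl, CH3), C5' (Br), C6'. Names follow IUPAC numbering; the Why lines use these labels.

Remark: C6 keeps one spatial arrangement from 1 to 18; its descriptor is S up to 17 and R in 18 only because the C5 hydroxyl raises the rank of C5. The C3 epimers of 2 and the epoxide diastereomers of 11 are carried as mixtures, since those centres are destroyed in the next step.

Step 1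
Reactants: 1 (S)-linalool [(3S)-3,7-dimethylocta-1,6-dien-3-ol]
Product: 2 (6S)-6-ethenyl-2,2,6-trimethyl-3-(phenylselanyl)oxane (mixture of C3 epimers)
Conditions: N-(phenylselanyl)phthalimide, camphorsulfonic acid (cat.), CH2Cl2, 0 °C to rt
Reagents that add atoms: N-(phenylselanyl)phthalimide, O=C1N([Se]c2ccccc2)C(=O)c2ccccc12
Why: Phenylselenoetherification: the seleniranium ion forms on the electron-rich trisubstituted alkene and the tertiary hydroxyl opens it at the more substituted carbon (Markovnikov, 6-endo), the acid keeping the addition reversible so that the oxane should be favoured over the oxolane; the carbinol stereocentre is not touched and the new C3 centre is destroyed in step 2.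

Step 2
Reactants: 2 (6S)-6-ethenyl-2,2,6-trimethyl-3-(phenylselanyl)oxane
Product: 4 (2S)-2,6,6-trimethyl-3,6-dihydro-2H-pyran-2-carbaldehyde, via selenoxide aldehyde 3 (not isolated)
Conditions: O3, CH2Cl2/MeOH, −78 °C; Me2S, then i-Pr2NH, −78 °C to rt
Reagents that add atoms: ozone, [O-][O+]=O
Why: Ozone oxidises the selenide to the selenoxide and cleaves the vinyl group while the ring is still saturated, and on warming the selenoxide undergoes syn-elimination toward C4, the only neighbour with hydrogen, so that C3=C4 forms only after the ozone has been purged (ozonolysis combined with selenoxide elimination); both C3 epimers converge and C6 has no hydrogen to lose.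

Step 3
Reactants: 4 (2S)-2,6,6-trimethyl-3,6-dihydro-2H-pyran-2-carbaldehyde; 5 (triphenylphosphoranylidene)acetaldehyde
Product: 6 (2E)-3-[(2S)-2,6,6-trimethyl-3,6-dihydro-2H-pyran-2-yl]prop-2-enal
Conditions: toluene, 80 °C
Reagents that add atoms: none
Why: Wittig reaction of a stabilised ylide, which should give the E-enal; the aldehyde is non-enolisable, so C6 cannot epimerise.

Step 4
Reactants: 6 (2E)-3-[(2S)-2,6,6-trimethyl-3,6-dihydro-2H-pyran-2-yl]prop-2-enal; 7 tert-butyl acetoacetate
Product: 10 (5S)-5-[(2S)-2,6,6-trimethyl-3,6-dihydro-2H-pyran-2-yl]cyclohex-2-en-1-one, via Michael adduct 8 (not isolated), via cyclised keto ester 9 (not isolated)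
Conditions: (R)-2-{bis[3,5-bis(trifluoromethyl)phenyl][(trimethylsilyl)oxy]methyl}pyrrolidine (10 mol %), PhCO2H (cat.), toluene, rt; then p-TsOH·H2O (20 mol %), toluene, 80 °C
Reagents that add atoms: none
Why: The (R)-configured diarylprolinol silyl ether condenses with 6 to an E-iminium ion in its s-trans form, whose Si face at C1' is blocked by the diaryl(silyloxy)methyl group, so the enol of 7 adds through its central carbon to the Re face of C1' and forms C1'–C6' with the (S) configuration. This is the known amine-catalysed asymmetric Michael addition of β-keto esters to enals, applied here to an enal whose β-carbon bears a fully substituted, oxygenated carbon. After hydrolysis of the enamine to adduct 8, TsOH enolises the methyl ketone toward C4', which attacks the aldehyde carbon C3' in a 6-(enolendo)-exo-trig aldol addition and loses water to give the conjugated keto ester 9; closure through the central carbon would need a four-membered ring, so the ketone is fixed at C5'. Acidolysis of the tert-butyl ester and decarboxylation of the β-keto acid then give 10. C1' is the only new stereocentre and is set by the catalyst; the resident quaternary C6 may reinforce or oppose it, and because C6 carries no hydrogen, neither dienamine formation nor epimerisation can erode the result. The step needs 1,4- over 1,2-addition, secured by iminium activation and the soft β-keto ester, and survival of the tertiary allylic ether, for which the acid is kept catalytic in a non-nucleophilic solvent.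

Step 5
Reactants: 10 (5S)-5-[(2S)-2,6,6-trimethyl-3,6-dihydro-2H-pyran-2-yl]cyclohex-2-en-1-one
Product: 11 (4S)-4-[(2S)-2,6,6-trimethyl-3,6-dihydro-2H-pyran-2-yl]-7-oxabicyclo[4.1.0]heptan-2-one (mixture of epoxide diastereomers)
Conditions: H2O2 (30% aq.), NaOH (cat.), MeOH, 0 °C
Reagents that add atoms: hydrogen peroxide, OO
Why: Weitz–Scheffer epoxidation: hydroperoxide anion adds only to the electron-poor C3'=C4' bond and leaves the isolated pyran alkene alone; the two new epoxide centres may form as a mixture because both are removed in step 6.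

Step 6
Reactants: 11 (4S)-4-[(2S)-2,6,6-trimethyl-3,6-dihydro-2H-pyran-2-yl]-7-oxabicyclo[4.1.0]heptan-2-one
Product: 13 (5S)-2-chloro-5-[(2S)-2,6,6-trimethyl-3,6-dihydro-2H-pyran-2-yl]cyclohex-2-en-1-one, via chlorohydrin 12 (not isolated)
Conditions: HCl (4 M in 1,4-dioxane), THF, 0 °C to rt
Reagents that add atoms: hydrogen chloride, Cl
Why: Ring opening of the α,β-epoxy ketone by chloride at the carbonyl-activated α-carbon C4' and acid-promoted dehydration of the resulting β-hydroxy ketone, the standard conversion of epoxy ketones into α-halo enones; no stereocentre is created.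

Step 7
Reactants: 13 (5S)-2-chloro-5-[(2S)-2,6,6-trimethyl-3,6-dihydro-2H-pyran-2-yl]cyclohex-2-en-1-one
Product: 15 (2S,5S)-2-chloro-2-methyl-5-[(2S)-2,6,6-trimethyl-3,6-dihydro-2H-pyran-2-yl]cyclohexan-1-one, via lithium enolate 14 (not isolated)
Conditions: LiBH(s-Bu)3, THF, −78 °C; then MeI, DMPU, −78 to 0 °C
Reagents that add atoms: iodomethane, CI
Why: Reductive alkylation of an enone: 1,4-hydride addition gives the C4'–C5' enolate regiospecifically, and iodomethane should attack C4' mainly along the axial direction of the half-chair in which the bulky C1' substituent is equatorial (chair-like transition state), placing CH3 axial and cis to that substituent with Cl equatorial; the minor C4' epimer would be removed by chromatography.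

Step 8
Reactants: 15 (2S,5S)-2-chloro-2-methyl-5-[(2S)-2,6,6-trimethyl-3,6-dihydro-2H-pyran-2-yl]cyclohexan-1-one
Product: 16 (1R,2S,5S)-2-chloro-2-methyl-5-[(2S)-2,6,6-trimethyl-3,6-dihydro-2H-pyran-2-yl]cyclohexan-1-ol
Conditions: LiBH(s-Bu)3, THF, −78 °C; then H2O
Reagents that add atoms: none
Why: Reduction with a bulky trialkylborohydride (steric approach control): hydride enters from the equatorial side, away from the axial hydrogens at C1' and C3', which should give the axial C5' alcohol; this alcohol is cis to the equatorial chlorine and therefore cannot close to an epoxide.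

Step 9
Reactants: 16 (1R,2S,5S)-2-chloro-2-methyl-5-[(2S)-2,6,6-trimethyl-3,6-dihydro-2H-pyran-2-yl]cyclohexan-1-ol
Product: 17 (2S)-2-[(1S,3S,4S)-3-bromo-4-chloro-4-methylcyclohexyl]-2,6,6-trimethyl-3,6-dihydro-2H-pyran
Conditions: PPh3, CBr4, CH2Cl2, 0 °C to reflux
Reagents that add atoms: tetrabromomethane, BrC(Br)(Br)Br
Why: Appel reaction: bromide displaces the axial oxyphosphonium group at C5' from the rear (SN2, inversion), which should give the equatorial bromide, cis to the C1' substituent and trans to chlorine; the equatorial chlorine is gauche to the leaving group and cannot participate.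

Step 10
Reactants: 17 (2S)-2-[(1S,3S,4S)-3-bromo-4-chloro-4-methylcyclohexyl]-2,6,6-trimethyl-3,6-dihydro-2H-pyran
Product: 18 (2R,3R)-2-[(1S,3S,4S)-3-bromo-4-chloro-4-methylcyclohexyl]-2,6,6-trimethyl-3,6-dihydro-2H-pyran-3-ol
Conditions: SeO2, 1,4-dioxane, 80 °C
Reagents that add atoms: selenium dioxide, O=[Se]=O
Why: Allylic hydroxylation with SeO2 (ene reaction followed by [2,3]-sigmatropic rearrangement): C5 carries the only allylic hydrogens and the double bond returns to C3=C4; with the cyclohexyl group equatorial and the C6 methyl axial, selenium should bond to C3 on the face away from the pseudoaxial C2 methyl and take the pseudoaxial C5 hydrogen on that same face, so that OH arrives cis to the cyclohexyl group, as the target requires.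

Compound list
1 | (S)-linalool, (3S)-3,7-dimethylocta-1,6-dien-3-ol | C=C[C@@](C)(O)CCC=C(C)C | starting material
2 | (6S)-6-ethenyl-2,2,6-trimethyl-3-(phenylselanyl)oxane, C3 epimers | CC1(C)C([Se]c2ccccc2)CC[C@@](C)(C=C)O1 | intermediate
3 | (2S)-2,6,6-trimethyl-5-(phenylseleninyl)oxane-2-carbaldehyde | CC1(C)C([Se](=O)c2ccccc2)CC[C@@](C)(C=O)O1 | intermediate
4 | (2S)-2,6,6-trimethyl-3,6-dihydro-2H-pyran-2-carbaldehyde | CC1(C)C=CC[C@@](C)(C=O)O1 | intermediate
5 | (triphenylphosphoranylidene)acetaldehyde | O=CC=P(c1ccccc1)(c1ccccc1)c1ccccc1 | starting material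
6 | (2E)-3-[(2S)-2,6,6-trimethyl-3,6-dihydro-2H-pyran-2-yl]prop-2-enal | CC1(C)C=CC[C@@](C)(/C=C/C=O)O1 | intermediate
7 | tert-butyl acetoacetate (tert-butyl 3-oxobutanoate) | CC(=O)CC(=O)OC(C)(C)C | starting material
8 | tert-butyl (3S)-2-acetyl-5-oxo-3-[(2S)-2,6,6-trimethyl-3,6-dihydro-2H-pyran-2-yl]pentanoate, C2 epimers | CC1(C)C=CC[C@@](C)([C@H](C(C(C)=O)C(=O)OC(C)(C)C)CC=O)O1 | intermediate
9 | tert-butyl (6S)-2-oxo-6-[(2S)-2,6,6-trimethyl-3,6-dihydro-2H-pyran-2-yl]cyclohex-3-ene-1-carboxylate, C1 epimers | CC1(C)C=CC[C@@](C)([C@H]2CC=CC(=O)C2C(=O)OC(C)(C)C)O1 | intermediate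
10 | (5S)-5-[(2S)-2,6,6-trimethyl-3,6-dihydro-2H-pyran-2-yl]cyclohex-2-en-1-one | CC1(C)C=CC[C@@](C)([C@H]2CC=CC(=O)C2)O1 | intermediate
11 | (4S)-4-[(2S)-2,6,6-trimethyl-3,6-dihydro-2H-pyran-2-yl]-7-oxabicyclo[4.1.0]heptan-2-one, epoxide diastereomers | CC1(C)C=CC[C@@](C)([C@H]2CC3OC3C(=O)C2)O1 | intermediate
12 | (5S)-2-chloro-3-hydroxy-5-[(2S)-2,6,6-trimethyl-3,6-dihydro-2H-pyran-2-yl]cyclohexan-1-one, C2/C3 diastereomers | CC1(C)C=CC[C@@](C)([C@H]2CC(O)C(Cl)C(=O)C2)O1 | intermediate
13 | (5S)-2-chloro-5-[(2S)-2,6,6-trimethyl-3,6-dihydro-2H-pyran-2-yl]cyclohex-2-en-1-one | CC1(C)C=CC[C@@](C)([C@H]2CC=C(Cl)C(=O)C2)O1 | intermediate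
14 | lithium (5S)-2-chloro-5-[(2S)-2,6,6-trimethyl-3,6-dihydro-2H-pyran-2-yl]cyclohex-1-en-1-olate | CC1(C)C=CC[C@@](C)([C@H]2CCC(Cl)=C([O-])C2)O1.[Li+] | intermediate
15 | (2S,5S)-2-chloro-2-methyl-5-[(2S)-2,6,6-trimethyl-3,6-dihydro-2H-pyran-2-yl]cyclohexan-1-one | CC1(C)C=CC[C@@](C)([C@H]2CC[C@](C)(Cl)C(=O)C2)O1 | intermediate
16 | (1R,2S,5S)-2-chloro-2-methyl-5-[(2S)-2,6,6-trimethyl-3,6-dihydro-2H-pyran-2-yl]cyclohexan-1-ol | CC1(C)C=CC[C@@](C)([C@H]2CC[C@](C)(Cl)[C@H](O)C2)O1 | intermediate
17 | (2S)-2-[(1S,3S,4S)-3-bromo-4-chloro-4-methylcyclohexyl]-2,6,6-trimethyl-3,6-dihydro-2H-pyran | CC1(C)C=CC[C@@](C)([C@H]2CC[C@](C)(Cl)[C@@H](Br)C2)O1 | intermediate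
18 | (2R,3R)-2-[(1S,3S,4S)-3-bromo-4-chloro-4-methylcyclohexyl]-2,6,6-trimethyl-3,6-dihydro-2H-pyran-3-ol | CC1(C)C=C[C@@H](O)[C@@](C)([C@H]2CC[C@](C)(Cl)[C@@H](Br)C2)O1 | target

Total step count: 10. Longest linear sequence: 10 steps, from 1 to 18.

Steps most likely to fail

Step 4. Carbon–carbon bond formation at the congested β-carbon of the iminium ion may be too slow. The catalyst may be mismatched with C6, which would give poor facial selectivity. The tertiary allylic ether may ionise in the hot acid stage. The fallback builds the ring by base-mediated chemistry from aldehyde 4 and rejoins the route at 10. A Horner–Wadsworth–Emmons reaction of 4 with diethyl (2-oxopropyl)phosphonate (Ba(OH)2, wet THF) would give (3E)-4-[(2S)-2,6,6-trimethyl-3,6-dihydro-2H-pyran-2-yl]but-3-en-2-one F1. Diethyl malonate with NaOEt in refluxing EtOH (Michael addition, then Claisen cyclisation) would convert it into ethyl 2,4-dioxo-6-[(2S)-2,6,6-trimethyl-3,6-dihydro-2H-pyran-2-yl]cyclohexane-1-carboxylate F2. Saponification, mild acidification and gentle warming would give 5-[(2S)-2,6,6-trimethyl-3,6-dihydro-2H-pyran-2-yl]cyclohexane-1,3-dione F3, in which C1' is not yet a stereocentre. O-Methylation (Me2SO4, K2CO3, acetone) would give 3-methoxy-5-[(2S)-2,6,6-trimethyl-3,6-dihydro-2H-pyran-2-yl]cyclohex-2-en-1-one F4 as both C5 epimers. Reduction with LiAlH4 followed by dilute aqueous acid (Stork–Danheiser transposition) would return to 10 together with its C1' epimer, (5R)-5-[(2S)-2,6,6-trimethyl-3,6-dihydro-2H-pyran-2-yl]cyclohex-2-en-1-one F5, which has to be separated by chromatography. This sequence avoids iminium activation and hot acid; its price is four extra operations and no control at C1'.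

Step 9. Displacement at a secondary carbon next to the quaternary C4' is slow, so E2 elimination toward C6' or migration of the antiperiplanar C4' methyl group may outrun substitution. The fallback separates activation from displacement, starting from 16 and rejoining at 17. Chloromethanesulfonyl chloride and pyridine (CH2Cl2, 0 °C) would give (1R,2S,5S)-2-chloro-2-methyl-5-[(2S)-2,6,6-trimethyl-3,6-dihydro-2H-pyran-2-yl]cyclohexyl chloromethanesulfonate F6, an isolable sulfonate more reactive than a mesylate. LiBr in DMPU at 50–60 °C would then displace it with inversion to give 17, without a phosphonium intermediate and with a high concentration of free bromide.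

Step 10. The ene reaction at an alkene flanked by two quaternary carbons may be slow, the allylic alcohol may be over-oxidised, and facial selectivity at C5 may be incomplete. The fallback sets C5 by hydride delivery instead of by the geometry of an ene reaction, starting from 17 and rejoining at 18. Allylic oxidation with CrO3·3,5-dimethylpyrazole (CH2Cl2, −20 °C) would give (2R)-2-[(1S,3S,4S)-3-bromo-4-chloro-4-methylcyclohexyl]-2,6,6-trimethyl-2H-pyran-3(6H)-one F7. Luche reduction (NaBH4, CeCl3·7H2O, MeOH, −78 °C) would then reduce only the carbonyl group, with hydride expected to enter from the face of the C6 methyl group, the smaller substituent on the neighbouring quaternary carbon, to give 18.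

Further compounds
F1 | step 4 | (3E)-4-[(2S)-2,6,6-trimethyl-3,6-dihydro-2H-pyran-2-yl]but-3-en-2-one | CC1(C)C=CC[C@@](C)(/C=C/C(C)=O)O1
F2 | step 4 | ethyl 2,4-dioxo-6-[(2S)-2,6,6-trimethyl-3,6-dihydro-2H-pyran-2-yl]cyclohexane-1-carboxylate | CC1(C)C=CC[C@@](C)(C2CC(=O)CC(=O)C2C(=O)OCC)O1
F3 | step 4 | 5-[(2S)-2,6,6-trimethyl-3,6-dihydro-2H-pyran-2-yl]cyclohexane-1,3-dione | CC1(C)C=CC[C@@](C)(C2CC(=O)CC(=O)C2)O1
F4 | step 4 | 3-methoxy-5-[(2S)-2,6,6-trimethyl-3,6-dihydro-2H-pyran-2-yl]cyclohex-2-en-1-one, C5 epimers | CC1(C)C=CC[C@@](C)(C2CC(=O)C=C(OC)C2)O1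
F5 | step 4 | (5R)-5-[(2S)-2,6,6-trimethyl-3,6-dihydro-2H-pyran-2-yl]cyclohex-2-en-1-one | CC1(C)C=CC[C@@](C)([C@@H]2CC=CC(=O)C2)O1
F6 | step 9 | (1R,2S,5S)-2-chloro-2-methyl-5-[(2S)-2,6,6-trimethyl-3,6-dihydro-2H-pyran-2-yl]cyclohexyl chloromethanesulfonate | CC1(C)C=CC[C@@](C)([C@H]2CC[C@](C)(Cl)[C@H](OS(=O)(=O)CCl)C2)O1
F7 | step 10 | (2R)-2-[(1S,3S,4S)-3-bromo-4-chloro-4-methylcyclohexyl]-2,6,6-trimethyl-2H-pyran-3(6H)-one | CC1(C)C=CC(=O)[C@@](C)([C@H]2CC[C@](C)(Cl)[C@@H](Br)C2)O1
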